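**Retrosynthetic overview**
- The strategy rests on C1'', a lone CH2 that joins C8 of ring A (ortho to the 7-hydroxyl, between C7 and C8a) to the stereocentre C2''. Cutting C8–C1'' and C1''–C2'' reduces the (S)-lavandulyl chain to formaldehyde plus the α-carbon of 5-methylhex-4-enal, on a kaempferol whose 3- and 4'-hydroxyls carry MOM groups.
- Both bonds are made in one operation: Mannich aminomethylation at C8, amine loss to the C7-oxo C8-methylene quinone methide, and enamine [4+2]. Rings A, B and C come intact from kaempferol; the only ring formed is a temporary dihydropyran lactol on O7/C8 (ring D), opened again in the next step.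
- The lactol carbon is then turned into the isopropenyl carbon (methyl Grignard, 7-O-MOM, oxidation, non-basic methylenation), and the three MOM groups are removed last.
- The flavonol partner is made from kaempferol through a temporary 7-O-benzyl group; the aldehyde comes from a Claisen rearrangement of 2-methylbut-3-en-2-ol with ethyl vinyl ether.

Key step: step 7

Remark: C2'' of the target is (S) by CIP analysis of the given SMILES; the lactol and carbinol carbons formed on the way are carried as epimer mixtures because both end up sp2, and formaldehyde is charged as paraformaldehyde.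

**Step 1**
Reactants: 1 2-methylbut-3-en-2-ol; 2 ethyl vinyl ether
Product: 5 5-methylhex-4-enal, via mixed acetal 3 (not isolated), via allyl vinyl ether 4 (not isolated)
Conditions: 2 (3 equiv), H3PO4 (85%, cat.), sealed vessel, 150 °C; distillation
Reagents that add atoms: none
Why: Acid-catalysed vinyl ether exchange (mixed acetal, loss of ethanol) followed by an aliphatic Claisen rearrangement, whose [3,3] shift converts the tertiary allyl vinyl ether into the γ,δ-unsaturated aldehyde with the trisubstituted alkene in place.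

**Step 2**
Reactants: 6 kaempferol
Product: 7 kaempferol 3,5,7,4'-tetraacetate
Conditions: Ac2O, pyridine, DMAP (cat.), 60 °C
Reagents that add atoms: acetic anhydride, CC(=O)OC(C)=O
Why: Exhaustive O-acylation, in which DMAP and gentle heating should esterify even the hydrogen-bonded 5-hydroxyl.

**Step 3**
Reactants: 7 kaempferol 3,5,7,4'-tetraacetate
Product: 9 7-O-benzylkaempferol 3,5,4'-triacetate, via 7-hydroxy triacetate 8 (not isolated)
Conditions: BnBr (1.2 equiv), K2CO3, acetone, reflux
Reagents that add atoms: benzyl bromide, BrCc1ccccc1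
Why: Selective deacetylation–alkylation: the 7-acetate is the ester of the most acidic phenol and should be cleaved first by carbonate in acetone, and the 7-phenoxide is benzylated at once (Williamson etherification) while the other three esters stay.

**Step 4**
Reactants: 9 7-O-benzylkaempferol 3,5,4'-triacetate
Product: 10 7-O-benzylkaempferol
Conditions: HCl (cat.), MeOH/THF, 50 °C
Reagents that add atoms: none
Why: Acid-catalysed transesterification with methanol removes the three acetates as methyl acetate and leaves the benzyl ether untouched.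

**Step 5**
Reactants: 10 7-O-benzylkaempferol
Product: 11 7-O-benzyl-3,4'-bis-O-(methoxymethyl)kaempferol
Conditions: MOMCl (2.6 equiv), iPr2NEt, CH2Cl2, 0 °C → rt
Reagents that add atoms: chloromethyl methyl ether, COCCl
Why: O-alkylation of the 3- and 4'-hydroxyls, while the 5-hydroxyl is held in a hydrogen bond to C4=O and is not alkylated under amine-base conditions.

**Step 6**
Reactants: 11 7-O-benzyl-3,4'-bis-O-(methoxymethyl)kaempferol
Product: 12 3,4'-bis-O-(methoxymethyl)kaempferol
Conditions: H2 (1 atm), Pd/C (10%), EtOAc/MeOH, rt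
Reagents that add atoms: none
Why: Hydrogenolysis of the benzyl ether frees the 7-hydroxyl, and the aryl MOM ethers and the tetrasubstituted C2=C3 bond of the pyranone should not be reduced under these mild conditions.

**Step 7**
Reactants: 12 3,4'-bis-O-(methoxymethyl)kaempferol; 13 formaldehyde; 5 5-methylhex-4-enal; 14 (R)-2-[diphenyl(trimethylsilyloxy)methyl]pyrrolidine (stoichiometric amine, recovered)
Product: 20 lactol (9S)-5,8-dihydroxy-3-(methoxymethoxy)-2-[4-(methoxymethoxy)phenyl]-9-(3-methylbut-2-en-1-yl)-9,10-dihydro-4H,8H-pyrano[2,3-h]chromen-4-one (both anomers at the lactol carbon), via hemiaminal 15 (not isolated), via Mannich base 16 (not isolated), via quinone methide 17 (not isolated), via enamine 18 (not isolated), via cyclic aminal 19 (not isolated)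
Conditions: 13 (0.95 equiv, as (CH2O)n), 14 (1.1 equiv), CH2Cl2/MeCN, 40 °C; then 5 (2.5 equiv), PhCO2H (20 mol%), 0 °C → rt; pH 5 acetate buffer work-up
Reagents that add atoms: none
Why: Proposed new method: 13 and 14 condense to hemiaminal 15 and, with loss of water, its methyleneiminium ion, which substitutes C8 of 12 (C8–C1'' bond, Mannich base 16); zwitterionic 16 then expels 14 to give the C7-oxo C8-methylene quinone methide 17, while the freed 14 converts 5 into the (E)-enamine 18, whose β-carbon bonds to the methide carbon (C1''–C2'' bond) as O7 closes on the iminium carbon, and water hydrolyses aminal 19 to lactol 20 with return of 14. The closest known reaction types are the C8 Mannich aminomethylation of 5,7-dihydroxyflavones, amine loss from phenolic Mannich bases to ortho-quinone methides, and diarylprolinol silyl ether catalysed formal [4+2] additions of aldehydes to ortho-quinone methides made in situ; new is their merger, with one chiral amine serving as Mannich amine, leaving group and enamine carrier. The dihydropyran ring closes by an inverse-electron-demand oxa-[4+2] cycloaddition of the 1-oxadiene O7=C7–C8=C1'' with the enamine alkene (in the stepwise limit a Michael addition followed by 6-exo-trig attack of O7 on the iminium carbon). C2'' is set by the amine: the C(Ph)2OTMS group of (R)-14 blocks the Si face of the s-trans (E)-enamine, so the methide carbon bonds to the Re face, which gives the (S) centre, and immediate lactol closure should keep this α-carbon from epimerising. The step needs C8 over C6 substitution, which rests on the known C8 preference of 5,7-dihydroxyflavones whose 5-hydroxyl is hydrogen-bonded to C4=O and on using less than one equivalent of 13; it also needs the enamine to meet 17 and not formaldehyde, which is secured by adding 5 only after 13 is consumed, and no achiral secondary amine is present to open a racemic channel.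

**Step 8**
Reactants: 20 lactol
Product: 22 carbinol 5,7-dihydroxy-8-[(2S)-2-(1-hydroxyethyl)-5-methylhex-4-en-1-yl]-3-(methoxymethoxy)-2-[4-(methoxymethoxy)phenyl]-4H-chromen-4-one (carbinol epimers), via open-chain aldehyde 21 (not isolated)
Conditions: MeMgBr (5 equiv), THF, −40 → 0 °C; then aq. NH4Cl
Reagents that add atoms: methylmagnesium bromide, C[Mg]Br
Why: Grignard addition: deprotonation opens the lactol to the phenoxide aldehyde 21, which should take up the methyl nucleophile faster than it enolises, so C2'' keeps its configuration and the new carbinol centre is formed as a mixture that the later oxidation removes.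

**Step 9**
Reactants: 22 carbinol
Product: 23 8-[(2S)-2-(1-hydroxyethyl)-5-methylhex-4-en-1-yl]-5-hydroxy-3,7-bis(methoxymethoxy)-2-[4-(methoxymethoxy)phenyl]-4H-chromen-4-one
Conditions: MOMCl (1.2 equiv), K2CO3, acetone, 0 °C → rt
Reagents that add atoms: chloromethyl methyl ether, COCCl
Why: Williamson-type O-alkylation of the phenoxide only, since K2CO3 deprotonates the acidic 7-hydroxyl but neither the secondary alcohol nor the hydrogen-bonded 5-hydroxyl.

**Step 10**
Reactants: 23 7-O-MOM carbinol
Product: 24 methyl ketone 8-[(2S)-2-acetyl-5-methylhex-4-en-1-yl]-5-hydroxy-3,7-bis(methoxymethoxy)-2-[4-(methoxymethoxy)phenyl]-4H-chromen-4-one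
Conditions: Dess–Martin periodinane, NaHCO3, CH2Cl2, 0 °C → rt
Reagents that add atoms: none
Why: Dess–Martin oxidation under buffered, non-enolising conditions should converge both carbinol epimers on one ketone, with the chelated 5-hydroxyl as the only free phenol.

**Step 11**
Reactants: 24 methyl ketone
Product: 25 5-hydroxy-3,7-bis(methoxymethoxy)-2-[4-(methoxymethoxy)phenyl]-8-[(2S)-5-methyl-2-(prop-1-en-2-yl)hex-4-en-1-yl]-4H-chromen-4-one
Conditions: Zn, CH2Br2, TiCl4, THF (preformed reagent, excess); then 24, CH2Cl2, 0 °C → rt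
Reagents that add atoms: dibromomethane, BrCBr
Why: Takai–Lombardo methylenation, in which the zinc–titanium gem-dimetallic methylene reagent adds to the ketone and eliminates metal oxide without a basic ylide, so the enolisable (S) centre next to the carbonyl should be kept and the chelated pyranone carbonyl (a vinylogous ester) should be left alone.

**Step 12**
Reactants: 25 tris-MOM ether
Product: 26 3,5,7-trihydroxy-2-(4-hydroxyphenyl)-8-[(2S)-5-methyl-2-(prop-1-en-2-yl)hex-4-en-1-yl]-4H-chromen-4-one (target)
Conditions: HCl (3 M aq.)/MeOH, 40 °C, stopped at full conversion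
Reagents that add atoms: none
Why: Acid-catalysed acetal exchange with methanol should remove the three aryl MOM groups as dimethoxymethane, and dilute acid at moderate temperature is chosen to spare the two alkenes.

**Compound list**
1 | 2-methylbut-3-en-2-ol | CC(C)(O)C=C | starting material
2 | ethyl vinyl ether | C=COCC | starting material
3 | 3-(1-ethoxyethoxy)-3-methylbut-1-ene (mixed acetal) | CCOC(C)OC(C)(C)C=C | intermediate
4 | 3-methyl-3-(vinyloxy)but-1-ene (allyl vinyl ether) | C=COC(C)(C)C=C | intermediate
5 | 5-methylhex-4-enal | CC(C)=CCCC=O | intermediate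
6 | kaempferol | O=c1c(O)c(-c2ccc(O)cc2)oc2cc(O)cc(O)c12 | starting material
7 | kaempferol 3,5,7,4'-tetraacetate | O=c1c(OC(C)=O)c(-c2ccc(OC(C)=O)cc2)oc2cc(OC(C)=O)cc(OC(C)=O)c12 | intermediate
8 | kaempferol 3,5,4'-triacetate (7-hydroxyl free, formed as its potassium phenoxide) | O=c1c(OC(C)=O)c(-c2ccc(OC(C)=O)cc2)oc2cc(O)cc(OC(C)=O)c12 | intermediate
9 | 7-O-benzylkaempferol 3,5,4'-triacetate | O=c1c(OC(C)=O)c(-c2ccc(OC(C)=O)cc2)oc2cc(OCc3ccccc3)cc(OC(C)=O)c12 | intermediate
10 | 7-O-benzylkaempferol | O=c1c(O)c(-c2ccc(O)cc2)oc2cc(OCc3ccccc3)cc(O)c12 | intermediate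
11 | 7-O-benzyl-3,4'-bis-O-(methoxymethyl)kaempferol | O=c1c(OCOC)c(-c2ccc(OCOC)cc2)oc2cc(OCc3ccccc3)cc(O)c12 | intermediate
12 | 3,4'-bis-O-(methoxymethyl)kaempferol | O=c1c(OCOC)c(-c2ccc(OCOC)cc2)oc2cc(O)cc(O)c12 | intermediate
13 | formaldehyde | C=O | starting material
14 | (R)-2-[diphenyl(trimethylsilyloxy)methyl]pyrrolidine | C[Si](C)(C)OC([C@H]1CCCN1)(c1ccccc1)c1ccccc1 | starting material
15 | N-(hydroxymethyl) derivative of 14 (hemiaminal, iminium precursor) | OCN1CCC[C@@H]1C(O[Si](C)(C)C)(c1ccccc1)c1ccccc1 | intermediate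
16 | C8 Mannich base: 12 carrying CH2–N(pyrrolidine of 14) at C8 | O=c1c(OCOC)c(-c2ccc(OCOC)cc2)oc2c(CN3CCC[C@@H]3C(O[Si](C)(C)C)(c3ccccc3)c3ccccc3)c(O)cc(O)c12 | intermediate
17 | 5-hydroxy-3-(methoxymethoxy)-2-[4-(methoxymethoxy)phenyl]-8-methylidene-4H-chromene-4,7(8H)-dione (ortho-quinone methide) | C=C1C(=O)C=C(O)C2=C1OC(c1ccc(OCOC)cc1)=C(OCOC)C2=O | intermediate
18 | (E)-enamine of 5 and 14 | CC(C)=CC/C=C/N1CCC[C@@H]1C(O[Si](C)(C)C)(c1ccccc1)c1ccccc1 | intermediate
19 | cyclic N,O-aminal: (9S)-pyrano[2,3-h]chromen-4-one of 20 with the amine of 14 at the lactol carbon in place of OH | C1(N2CCC[C@@H]2C(O[Si](C)(C)C)(c2ccccc2)c2ccccc2)Oc2cc(O)c3c(=O)c(OCOC)c(-c4ccc(OCOC)cc4)oc3c2C[C@@H]1CC=C(C)C | intermediate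
20 | (9S)-5,8-dihydroxy-3-(methoxymethoxy)-2-[4-(methoxymethoxy)phenyl]-9-(3-methylbut-2-en-1-yl)-9,10-dihydro-4H,8H-pyrano[2,3-h]chromen-4-one (lactol, both anomers at the lactol carbon) | OC1Oc2cc(O)c3c(=O)c(OCOC)c(-c4ccc(OCOC)cc4)oc3c2C[C@@H]1CC=C(C)C | intermediate
21 | (2S)-2-({5,7-dihydroxy-3-(methoxymethoxy)-2-[4-(methoxymethoxy)phenyl]-4-oxo-4H-chromen-8-yl}methyl)-5-methylhex-4-enal (open-chain tautomer) | O=C[C@@H](CC=C(C)C)Cc1c(O)cc(O)c2c(=O)c(OCOC)c(-c3ccc(OCOC)cc3)oc12 | intermediate
22 | 5,7-dihydroxy-8-[(2S)-2-(1-hydroxyethyl)-5-methylhex-4-en-1-yl]-3-(methoxymethoxy)-2-[4-(methoxymethoxy)phenyl]-4H-chromen-4-one (carbinol epimers) | CC(O)[C@@H](CC=C(C)C)Cc1c(O)cc(O)c2c(=O)c(OCOC)c(-c3ccc(OCOC)cc3)oc12 | intermediate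
23 | 8-[(2S)-2-(1-hydroxyethyl)-5-methylhex-4-en-1-yl]-5-hydroxy-3,7-bis(methoxymethoxy)-2-[4-(methoxymethoxy)phenyl]-4H-chromen-4-one | CC(O)[C@@H](CC=C(C)C)Cc1c(OCOC)cc(O)c2c(=O)c(OCOC)c(-c3ccc(OCOC)cc3)oc12 | intermediate
24 | 8-[(2S)-2-acetyl-5-methylhex-4-en-1-yl]-5-hydroxy-3,7-bis(methoxymethoxy)-2-[4-(methoxymethoxy)phenyl]-4H-chromen-4-one | CC(=O)[C@@H](CC=C(C)C)Cc1c(OCOC)cc(O)c2c(=O)c(OCOC)c(-c3ccc(OCOC)cc3)oc12 | intermediate
25 | 5-hydroxy-3,7-bis(methoxymethoxy)-2-[4-(methoxymethoxy)phenyl]-8-[(2S)-5-methyl-2-(prop-1-en-2-yl)hex-4-en-1-yl]-4H-chromen-4-one | C=C(C)[C@@H](CC=C(C)C)Cc1c(OCOC)cc(O)c2c(=O)c(OCOC)c(-c3ccc(OCOC)cc3)oc12 | intermediate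
26 | 3,5,7-trihydroxy-2-(4-hydroxyphenyl)-8-[(2S)-5-methyl-2-(prop-1-en-2-yl)hex-4-en-1-yl]-4H-chromen-4-one | C=C(C)[C@@H](CC=C(C)C)Cc1c(O)cc(O)c2c(=O)c(O)c(-c3ccc(O)cc3)oc12 | target

**Step count**
Total: 12 steps. Longest linear sequence: 11 steps (kaempferol 6 to 26, steps 2–12); step 1 is a one-step side branch.

**Steps most likely to fail**

1. Step 7. Aminomethylation may spread to C6 or to both positions, amine loss from the Mannich base may be too slow at a temperature that still gives good face selectivity, and the quinone methide may oligomerise or be captured by phenols before the enamine reaches it. The fallback sets out from 12 and comes back at 20, and uses only known reaction types in separate operations. 12 is aminomethylated with aqueous dimethylamine and 13 (dioxane, rt → 50 °C) to the 8-(dimethylaminomethyl) compound F1. Heating F1 with TolSO2Na and AcOH (1 equiv) in DMF at 80 °C exchanges the amine for sulfinate by way of the quinone methide and should give the bench-stable 8-(p-tolylsulfonylmethyl) compound F2. F2, 5, 14 (20 mol%) and NaHCO3 in CH2Cl2/water at 0 °C then release 17 by base-induced loss of sulfinate, with no secondary amine other than the catalyst present, and the catalytic enamine [4+2] and hydrolysis should deliver 20.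

2. Step 11. The reagent may be held up by the 5-hydroxy-4-keto chelate so that methylenation stalls, its Lewis-acidic components may strip a MOM group, or slow conversion may allow enolisation and loss of configuration at C2''. The fallback sets out from 24 and comes back at 25 by a two-stage Peterson olefination. Me3SiCH2MgCl with CeCl3 (THF, −78 °C, a non-enolising organocerium addition) should give the β-hydroxysilane F3. KH in THF (0 °C → rt) then eliminates silanolate to give 25; at that stage the stereocentre is no longer next to a carbonyl.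

3. Step 12. Protonation of the isopropenyl or prenyl alkene may be followed by ring closure of the 7-hydroxyl onto the side chain (chroman formation) or by addition of methanol or chloride. The fallback sets out from 25 and comes back at 26 without protic acid. Et3SiOTf with 2,2'-bipyridyl (CH2Cl2, 0 °C) should exchange the three aryl MOM ethers for silyl ethers and give the tris(triethylsilyl) ether F4. Buffered fluoride (Bu4NF/AcOH, THF, 0 °C) then frees the phenols to give 26.

**Further compounds**
F1 | step 7 | 8-[(dimethylamino)methyl]-5,7-dihydroxy-3-(methoxymethoxy)-2-[4-(methoxymethoxy)phenyl]-4H-chromen-4-one | CN(C)Cc1c(O)cc(O)c2c(=O)c(OCOC)c(-c3ccc(OCOC)cc3)oc12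
F2 | step 7 | 5,7-dihydroxy-3-(methoxymethoxy)-2-[4-(methoxymethoxy)phenyl]-8-[(4-methylphenyl)sulfonylmethyl]-4H-chromen-4-one | Cc1ccc(cc1)S(=O)(=O)Cc1c(O)cc(O)c2c(=O)c(OCOC)c(-c3ccc(OCOC)cc3)oc12
F3 | step 11 | 5-hydroxy-8-[(2S)-2-(2-hydroxy-1-(trimethylsilyl)propan-2-yl)-5-methylhex-4-en-1-yl]-3,7-bis(methoxymethoxy)-2-[4-(methoxymethoxy)phenyl]-4H-chromen-4-one (carbinol epimers) | CC(O)(C[Si](C)(C)C)[C@@H](CC=C(C)C)Cc1c(OCOC)cc(O)c2c(=O)c(OCOC)c(-c3ccc(OCOC)cc3)oc12
F4 | step 12 | 5-hydroxy-8-[(2S)-5-methyl-2-(prop-1-en-2-yl)hex-4-en-1-yl]-3,7-bis(triethylsilyloxy)-2-[4-(triethylsilyloxy)phenyl]-4H-chromen-4-one | C=C(C)[C@@H](CC=C(C)C)Cc1c(O[Si](CC)(CC)CC)cc(O)c2c(=O)c(O[Si](CC)(CC)CC)c(-c3ccc(O[Si](CC)(CC)CC)cc3)oc12
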